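**Strategy.** The isoflavanone is cut at C3–C1′ (Pd α-arylation of 5,7-dimethoxychroman-4-one), and the B-ring 2,2-dimethyl-2H-pyran is made by a one-carbon ring expansion. A (2,2-dimethyl-2,3-dihydrobenzofuran-3-yl)methanol is ionised at its CH2OH carbon. The arene carbon that becomes C4a, para to the methoxy group and ortho to the ring oxygen, migrates (phenonium 1,2-shift), and proton loss gives O1–C2(Me)2–C3=C4–C4a–C8a in one operation, erasing the precursor's only stereocentre. The precursor comes from a 2,2-dimethylcoumaranone by methylenation and hydroboration. The (3S) centre is set afterwards by transfer hydrogenation with dynamic kinetic resolution, reoxidation and chelation-controlled 5-O-demethylation.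

Key step: step 4

Assumption: 5,7-dimethoxychroman-4-one (11) is taken as a catalogue compound. Chromene numbering (O1, C2, C3, C4, C4a, C8a) is used for the pyran ring of the B-ring unit.

**Step 1**
Reactants: 1 1-bromo-2,4-dimethoxybenzene; 2 2-bromo-2-methylpropanoyl bromide
Product: 5 5-bromo-6-methoxy-2,2-dimethyl-1-benzofuran-3(2H)-one, via dimethoxy bromo ketone 3 (not isolated), via bromo ketophenol 4 (not isolated)
Conditions: AlCl3 (2.5 equiv), CH2Cl2, 0 °C → rt; aq. HCl work-up; then K2CO3, acetone, rt
Reagents that add atoms: none
Why: Friedel–Crafts acylation should occur at C5 of 1 (para and ortho to the two methoxy groups), AlCl3 then cleaves the carbonyl-chelated ortho-methoxy group, and the phenoxide closes the furanone by intramolecular O-alkylation of the α-bromo ketone (5-exo-tet); Nazarov-type closure to an indanone is disfavoured because the only free ortho carbon is meta to both oxygens.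

**Step 2**
Reactants: 5 5-bromo-6-methoxy-2,2-dimethyl-1-benzofuran-3(2H)-one
Product: 6 5-bromo-6-methoxy-2,2-dimethyl-3-methylidene-2,3-dihydro-1-benzofuran
Conditions: Ph3PCH3Br, KOt-Bu, THF, 0 °C → reflux
Reagents that add atoms: methyltriphenylphosphonium bromide, C[P+](c1ccccc1)(c1ccccc1)c1ccccc1.[Br-]
Why: Wittig methylenation of a non-enolisable aryl ketone (C2 is quaternary), so the ylide can only add to the carbonyl, and the exocyclic alkene cannot isomerise into the ring.

**Step 3**
Reactants: 6 5-bromo-6-methoxy-2,2-dimethyl-3-methylidene-2,3-dihydro-1-benzofuran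
Product: 8 rac-(5-bromo-6-methoxy-2,2-dimethyl-2,3-dihydro-1-benzofuran-3-yl)methanol, via B-alkyl-9-BBN adduct 7 (not isolated)
Conditions: 9-BBN, THF, 60 °C; then NaOH, H2O2, 0 °C → rt
Reagents that add atoms: hydrogen peroxide, OO
Why: Hydroboration–oxidation places boron on the terminal CH2 of the 1,1-disubstituted alkene for steric reasons (anti-Markovnikov alcohol); the new C3 stereocentre is formed racemic, which is of no consequence because step 4 destroys it.

**Step 4**
Reactants: 8 rac-(5-bromo-6-methoxy-2,2-dimethyl-2,3-dihydro-1-benzofuran-3-yl)methanol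
Product: 10 6-bromo-7-methoxy-2,2-dimethyl-2H-chromene, via primary triflate 9 (not isolated)
Conditions: Tf2O, 2,6-di-tert-butyl-4-methylpyridine, CH2Cl2, −78 °C → rt
Reagents that add atoms: none
Why: Triflation gives a neopentyl-type primary triflate that cannot undergo SN2 and should ionise with anchimeric assistance: the ipso carbon C3a, para to the 6-methoxy group and ortho to the ring oxygen, attacks the CH2 carbon to give a spiro-cyclopropyl phenonium ion, whose old C3–C3a bond then breaks while the hindered base removes a proton from the former CH2, giving the O1–C2(Me)2–C3=C4–C4a–C8a ring. The closest known reaction type is the aryl-assisted Wagner–Meerwein (neophyl/phenonium) ring expansion of benzo-fused cycloalkylmethyl sulfonates and of 3-(halomethyl)indolines. The six-membered ring is closed not by an exo or endo cyclisation but by a 1,2-aryl shift (formally a 3-exo-tet ipso attack followed by cleavage of the old C3–aryl bond), which inserts the exocyclic carbon into the five-membered ring as C4. No stereocentre is formed, and the only stereocentre of 8 becomes the sp2 carbon C3, so racemic 8 suffices. The step needs expansion to win over substitution, fragmentation and acid-induced oligomerisation of the electron-rich chromene: the neopentyl position blocks the first, the two donor oxygens on the migrating arene favour migration, and the non-nucleophilic base buffers the triflic acid. A competing shift of C2, or Grob-type C2–C3 cleavage followed by Prins-type reclosure, would pass through the 4-chromanyl cation to the same chromene, so the cationic pathways converge.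

**Step 5**
Reactants: 10 6-bromo-7-methoxy-2,2-dimethyl-2H-chromene; 11 5,7-dimethoxychroman-4-one
Product: 12 rac-5,7-dimethoxy-3-(7-methoxy-2,2-dimethyl-2H-chromen-6-yl)chroman-4-one
Conditions: Pd2(dba)3 (cat.), XPhos (cat.), NaOt-Bu (2.2 equiv), toluene, 80 °C
Reagents that add atoms: none
Why: Palladium-catalysed α-arylation of the ketone enolate (Buchwald–Hartwig type) should stop at monoarylation because the product is held as its hindered, stabilised enolate; C3 is formed racemic and is corrected in step 6.

**Step 6**
Reactants: 12 rac-5,7-dimethoxy-3-(7-methoxy-2,2-dimethyl-2H-chromen-6-yl)chroman-4-one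
Product: 13 (3S,4S)-5,7-dimethoxy-3-(7-methoxy-2,2-dimethyl-2H-chromen-6-yl)chroman-4-ol (cis)
Conditions: RuCl[(S,S)-TsDPEN](p-cymene) (cat.), HCO2H/Et3N (1:5), EtOAc, 40 °C
Reagents that add atoms: none
Why: Noyori–Ikariya asymmetric transfer hydrogenation with dynamic kinetic resolution: Et3N racemises C3 through the enol, the (S,S)-catalyst sets C4 as S (as for 4-chromanone), and hydride is delivered anti to the C3 aryl group, so only the (3S)-ketone is consumed and the cis-(3S,4S) alcohol should result; the amine-rich medium also protects the acid-labile benzylic alcohol.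

**Step 7**
Reactants: 13 (3S,4S)-5,7-dimethoxy-3-(7-methoxy-2,2-dimethyl-2H-chromen-6-yl)chroman-4-ol
Product: 14 (3S)-5,7-dimethoxy-3-(7-methoxy-2,2-dimethyl-2H-chromen-6-yl)chroman-4-one
Conditions: Dess–Martin periodinane, NaHCO3, CH2Cl2, 0 °C
Reagents that add atoms: none
Why: Dess–Martin oxidation under buffered, non-basic conditions should return the ketone without touching the C3–H bond or the chromene alkene, so the (3S) configuration set in step 6 is kept.

**Step 8**
Reactants: 14 (3S)-5,7-dimethoxy-3-(7-methoxy-2,2-dimethyl-2H-chromen-6-yl)chroman-4-one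
Product: 15 (3S)-5-hydroxy-7-methoxy-3-(7-methoxy-2,2-dimethyl-2H-chromen-6-yl)chroman-4-one
Conditions: BCl3 (1 M in CH2Cl2), CH2Cl2, −78 → −20 °C; then H2O, 0 °C
Reagents that add atoms: none
Why: Chelation-controlled ether cleavage: BCl3 forms a six-membered chelate between C4=O and the peri 5-methoxy oxygen and only that methyl group is removed by chloride, while the 7- and 7′-methoxy groups are not chelated; no base is present at low temperature, so C3 should not enolise.

**Compound list**
1 | 1-bromo-2,4-dimethoxybenzene | COc1ccc(Br)c(OC)c1 | starting material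
2 | 2-bromo-2-methylpropanoyl bromide | CC(C)(Br)C(=O)Br | starting material
3 | 2-bromo-1-(5-bromo-2,4-dimethoxyphenyl)-2-methylpropan-1-one | COc1cc(OC)c(cc1Br)C(=O)C(C)(C)Br | intermediate
4 | 2-bromo-1-(5-bromo-2-hydroxy-4-methoxyphenyl)-2-methylpropan-1-one | COc1cc(O)c(cc1Br)C(=O)C(C)(C)Br | intermediate
5 | 5-bromo-6-methoxy-2,2-dimethyl-1-benzofuran-3(2H)-one | COc1cc2OC(C)(C)C(=O)c2cc1Br | intermediate
6 | 5-bromo-6-methoxy-2,2-dimethyl-3-methylidene-2,3-dihydro-1-benzofuran | COc1cc2OC(C)(C)C(=C)c2cc1Br | intermediate
7 | rac-9-[(5-bromo-6-methoxy-2,2-dimethyl-2,3-dihydro-1-benzofuran-3-yl)methyl]-9-borabicyclo[3.3.1]nonane | COc1cc2OC(C)(C)C(CB3C4CCCC3CCC4)c2cc1Br | intermediate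
8 | rac-(5-bromo-6-methoxy-2,2-dimethyl-2,3-dihydro-1-benzofuran-3-yl)methanol | COc1cc2OC(C)(C)C(CO)c2cc1Br | intermediate
9 | rac-(5-bromo-6-methoxy-2,2-dimethyl-2,3-dihydro-1-benzofuran-3-yl)methyl trifluoromethanesulfonate | COc1cc2OC(C)(C)C(COS(=O)(=O)C(F)(F)F)c2cc1Br | intermediate
10 | 6-bromo-7-methoxy-2,2-dimethyl-2H-chromene | COc1cc2OC(C)(C)C=Cc2cc1Br | intermediate
11 | 5,7-dimethoxychroman-4-one | COc1cc(OC)c2C(=O)CCOc2c1 | starting material
12 | rac-5,7-dimethoxy-3-(7-methoxy-2,2-dimethyl-2H-chromen-6-yl)chroman-4-one | COc1cc(OC)c2c(c1)OCC(c1cc3c(cc1OC)OC(C)(C)C=C3)C2=O | intermediate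
13 | (3S,4S)-5,7-dimethoxy-3-(7-methoxy-2,2-dimethyl-2H-chromen-6-yl)chroman-4-ol | COc1cc(OC)c2c(c1)OC[C@H](c1cc3c(cc1OC)OC(C)(C)C=C3)[C@@H]2O | intermediate
14 | (3S)-5,7-dimethoxy-3-(7-methoxy-2,2-dimethyl-2H-chromen-6-yl)chroman-4-one | COc1cc(OC)c2c(c1)OC[C@H](c1cc3c(cc1OC)OC(C)(C)C=C3)C2=O | intermediate
15 | (3S)-5-hydroxy-7-methoxy-3-(7-methoxy-2,2-dimethyl-2H-chromen-6-yl)chroman-4-one | COc1cc(O)c2c(c1)OC[C@H](c1cc3c(cc1OC)OC(C)(C)C=C3)C2=O | target

**Total step count:** 8. **Longest linear sequence:** 8 steps (1 → 15; compound 11 is bought).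

**Steps most likely to fail**

Step 4 (ring expansion). The triflate may ionise with fragmentation of the C2–C3 bond instead of clean aryl migration, or the electron-rich chromene may oligomerise under the triflic acid released. The fallback moves the one-carbon expansion to the ketone oxidation level. It sets out from alkene 6: [hydroxy(tosyloxy)iodo]benzene in 95% methanol should add iodine(III) to the terminal CH2 and trigger the 1,2-aryl shift with loss of iodobenzene, giving 6-bromo-7-methoxy-2,2-dimethylchroman-3-one F1. NaBH4 in methanol would then give rac-6-bromo-7-methoxy-2,2-dimethylchroman-3-ol F2. Burgess reagent in benzene at 50 °C should remove water by syn-elimination towards the benzylic C4–H, the only β-hydrogens available because C2 is quaternary. The fallback comes back to the route at chromene 10.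

Step 6 (transfer hydrogenation with dynamic kinetic resolution). Hydride transfer to the hindered, peri-methoxylated carbonyl may be too slow, or the 2,4,6-trioxygenated benzylic alcohol may ionise and eliminate, which would destroy C3. The fallback sets the centre by enantioselective protonation and avoids the alcohol. It sets out from racemic ketone 12: TBSOTf and Et3N in CH2Cl2 should give tert-butyl{[5,7-dimethoxy-3-(7-methoxy-2,2-dimethyl-2H-chromen-6-yl)-2H-chromen-4-yl]oxy}dimethylsilane F3. Protonation of this silyl enol ether with a BINOL-derived chiral N-triflyl thiophosphoramide catalyst and phenol as stoichiometric proton source (toluene, low temperature) would give the ketone directly. The catalyst enantiomer is chosen to deliver the (3S) product, and the fallback comes back to the route at 14.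

Step 8 (5-O-demethylation). Lewis-acid-promoted enolisation during the ether cleavage may erode the C3 configuration. The fallback moves the demethylation in front of the stereo-defining step. It sets out from racemic ketone 12: BCl3 (or MgI2·OEt2) should give rac-5-hydroxy-7-methoxy-3-(7-methoxy-2,2-dimethyl-2H-chromen-6-yl)chroman-4-one F4, where epimerisation costs nothing. Transfer hydrogenation with the same (S,S)-catalyst and dynamic kinetic resolution would give (3S,4S)-7-methoxy-3-(7-methoxy-2,2-dimethyl-2H-chromen-6-yl)chromane-4,5-diol F5. Activated MnO2 in CH2Cl2 should then oxidise only the benzylic alcohol under neutral conditions, and the fallback comes back to the route at target 15.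

**Further compounds**
F1 | step 4 | 6-bromo-7-methoxy-2,2-dimethylchroman-3-one | COc1cc2OC(C)(C)C(=O)Cc2cc1Br
F2 | step 4 | rac-6-bromo-7-methoxy-2,2-dimethylchroman-3-ol | COc1cc2OC(C)(C)C(O)Cc2cc1Br
F3 | step 6 | tert-butyl{[5,7-dimethoxy-3-(7-methoxy-2,2-dimethyl-2H-chromen-6-yl)-2H-chromen-4-yl]oxy}dimethylsilane | COc1cc(OC)c2c(c1)OCC(c1cc3c(cc1OC)OC(C)(C)C=C3)=C2O[Si](C)(C)C(C)(C)C
F4 | step 8 | rac-5-hydroxy-7-methoxy-3-(7-methoxy-2,2-dimethyl-2H-chromen-6-yl)chroman-4-one | COc1cc(O)c2c(c1)OCC(c1cc3c(cc1OC)OC(C)(C)C=C3)C2=O
F5 | step 8 | (3S,4S)-7-methoxy-3-(7-methoxy-2,2-dimethyl-2H-chromen-6-yl)chromane-4,5-diol | COc1cc(O)c2c(c1)OC[C@H](c1cc3c(cc1OC)OC(C)(C)C=C3)[C@@H]2O
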